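Remark on the chemistry: the target has no stereogenic unit. Alkene 6 is expected as an E/Z mixture and is carried on as such, because step 4 saturates it.

## Analysis of the target

Target 20 (C28H26O5) is an open-chain bis(bibenzyl): four benzene rings joined by two CH2–CH2 bridges (ring A to ring B, ring C to ring D) and one diaryl ether oxygen (ring B to ring C). Ring A is a 3-hydroxyphenyl group. Ring B is 1,4-disubstituted by the bridge and the ether oxygen. Ring C carries a hydroxyl ortho to the ether oxygen and para to its bridge. Ring D is a 3-alkylcatechol. There is no stereocenter and no stereogenic double bond; the route only passes through one racemic carbinol centre that is erased in the same flask. The four free phenols, above all the ring D catechol and the ortho-aryloxyphenol of ring C, are prone to oxidation, so they are kept masked until the last step. The difficulty is regiochemical: three different oxygenation patterns, an unsymmetrical diaryl ether, and a ring A hydroxyl meta to its alkyl chain, which ortho/para-directed arene chemistry does not deliver. The strategy rests on ring A: its bridge carbon C1 and hydroxyl carbon C3 stand in the same 1,3-relation as the carbonyl carbon and the ethoxy-bearing carbon of 3-ethoxycyclohex-2-en-1-one 14. Ring A is therefore brought in as a six-membered enone and aromatized late.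

## Retrosynthetic reasoning

**20 to 19.** The three O–CH3 bonds on rings C and D are cut last. Methyl ethers survive base, organomagnesium chemistry, hydrogenation and aerobic palladium catalysis, and one Lewis-acid treatment removes all three. The forward step must cleave them without touching the diaryl ether.

**19 to 17.** The ring A phenol is traced back to cyclohexenone 17, one oxidation level lower. Forward, a single dehydrogenation gives dienone 18, which tautomerizes to 19. This turns the meta-hydroxyl problem into a ketone placement problem.

**17 to 13 and 14.** The bond between ring A and its bridge CH2 is cut. This is preferred over the central CH2–CH2 bond because 14 supplies all six ring A carbons with both functional positions already 1,3-related. Forward, Grignard reagent 15 from bromide 13 adds to the carbonyl of 14, and acid converts adduct 16 into 17 with transposition of the enone.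

**13 to 9.** The 2-bromoethyl arm is reduced to a formyl group by functional-group interconversion: bromide 13 from alcohol 12, 12 from styrene 10 by anti-Markovnikov hydration through borane 11, and 10 from aldehyde 9 by one-carbon olefination. The formyl group is wanted because it activates the next disconnection.

**9 to 7 and 8.** The diaryl ether is cut at the ring B carbon–oxygen bond. Ring B can carry a para formyl group and a fluoride leaving group (8), whereas ring C is electron-rich and can only act as the nucleophile (phenol 7). Forward, this is a nucleophilic aromatic substitution.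

**7 to 2 and 4.** The C–D bridge is cut at its central bond, written as the alkene of stilbene 6. Forward, ylide 5 from phosphonium salt 4 condenses with aldehyde 2, and one hydrogenation saturates the alkene and removes the benzyl group to free the phenol of 7.

**2 to 1, and 4 to 3.** Aldehyde 2 is the benzyl ether of isovanillin 1, which already has the ring C pattern (chain carbon, hydroxyl meta, methoxy para). Salt 4 comes in one step from alcohol 3, which carries the ring D oxygens.

## Alternatives that were turned down

**Alternative 1: ring C by Michael–aldol annulation.**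
- Disconnection: ring C is opened across two C–C bonds, giving 4-(2,3-dimethoxyphenyl)butanal A2 and aryloxymethyl vinyl ketone A3.
- Forward key step: pyrrolidine A4 converts A2 into its enamine, which adds to A3. The resulting 1,5-keto aldehyde closes by aldol condensation from the aryloxy-bearing methylene, the only position that can form a six-membered ring, to give racemic enone A1. Dehydrogenation would then give ring C.
- For it: the 1,2,4-pattern of ring C is fixed by construction, as securely as the chosen route fixes it through 1. The ether oxygen is installed by simple O-alkylation of a phenol, so no hot substitution step is needed; on that point it is the stronger plan.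
- Against it: A3 is a polymerization-prone enone that must be made from a ring A–ring B bibenzyl phenol, which itself needs an olefination and hydrogenation. A2 needs a three-carbon homologation and can self-condense under amine catalysis. The late dehydrogenation would act on an α-aryloxy enone, a less-tested substrate than the plain 3-alkyl enone 17.
- Comparison: it needs two bibenzyl assemblies plus two fragment syntheses, whereas the chosen route buys its six-membered ring as 14 and stays shorter.

**Alternative 2: ring A by [3+3] cyclization to a salicylate.**
- Disconnection: ring A is split into two three-carbon pieces, 1-methoxy-1,3-bis(trimethylsilyloxy)buta-1,3-diene A6 and β-keto acetal A7.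
- Forward key step: TiCl4 A8 promotes attack of the diene terminus on the acetal carbon and of its central carbon on the ketone, giving methyl 6-alkylsalicylate A5. Saponification and decarboxylation would leave the hydroxyl meta to the chain.
- For it: the regiochemistry is built in, and ring A arrives as an arene with no oxidative step near the electron-rich rings C and D, which is a real advantage over step 10. A7 should be reachable from aldehyde 9 in about two steps, so the overall step count is about equal.
- Against it: the ester carbon is built only to be removed. A 2,6-disubstituted, hydrogen-bonded benzoate saponifies slowly, and salicylic acid decarboxylation needs strong heating. The step uses a moisture-sensitive bis-silyl diene and stoichiometric TiCl4 on a substrate with four Lewis-basic ether oxygens.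
- Comparison: the chosen route offers a bought ring, no throw-away carbon and milder operations, at the price of one oxidation.

**Alternative 3: Friedel–Crafts acylation of a preformed diaryl ether.**
- Disconnection: the bond between ring C and the first bridge carbon, giving (2,3-dimethoxyphenyl)acetyl chloride A10 and methyl 4-(2-methoxyphenoxy)benzoate A11.
- Forward key step: SnCl4 A12 mediates acylation of A11 para to the methoxy group to give deoxybenzoin A9.
- For it: it is the shortest access to a ring B–C–D skeleton, since A11 comes from one substitution step. Up to that stage it beats the chosen route in step economy.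
- Against it: the regiochemistry rests on a preference between two oxygen donors on one ring (methoxy against aryloxy) rather than on structure, and an isomer acylated para to the aryloxy oxygen would be hard to separate. A10 carries its own activated ring and can self-acylate or form a ketene. SnCl4 can cleave a methoxy group next to the new carbonyl. The ketone must then be deoxygenated, and the ester must still be turned into the A–B bridge by reduction, olefination and hydrogenation, so the meta-phenol of ring A is not addressed in any new way.
- Comparison: the chosen route fixes every substitution pattern by its starting materials (1, 3, 8, 14) and by mechanism, and places its risk in one well-understood C–C bond formation.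

Key step: step 9

## Route

Step 1
Reactants: 1 isovanillin (3-hydroxy-4-methoxybenzaldehyde)
Product: 2 3-(benzyloxy)-4-methoxybenzaldehyde
Conditions: BnBr, K2CO3, DMF, rt
Reagents that add atoms: benzyl bromide, BrCc1ccccc1
Why: Williamson ether synthesis on the phenoxide; the benzyl group masks the phenol during the ylide step and is removed in step 4 without an extra operation.

Step 2
Reactants: 3 2,3-dimethoxybenzyl alcohol
Product: 4 (2,3-dimethoxybenzyl)triphenylphosphonium bromide
Conditions: PPh3·HBr, MeCN, reflux
Reagents that add atoms: triphenylphosphine hydrobromide, Br.c1ccc(cc1)P(c1ccccc1)c1ccccc1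
Why: Acid-promoted ionization of the electron-rich benzylic alcohol and capture by triphenylphosphine give the phosphonium salt directly, a standard one-step preparation of benzylic Wittig salts.

Step 3
Reactants: 4 (2,3-dimethoxybenzyl)triphenylphosphonium bromide; 2 3-(benzyloxy)-4-methoxybenzaldehyde
Product: 6 2-(benzyloxy)-4-[2-(2,3-dimethoxyphenyl)ethenyl]-1-methoxybenzene (E/Z mixture), via benzylic phosphonium ylide 5 (not isolated)
Conditions: KOtBu, THF, 0 °C; then 2, 0 °C → rt
Reagents that add atoms: none
Why: Wittig olefination with a semi-stabilized ylide forms the C–D bridge carbons; the expected E/Z mixture is of no consequence because both isomers converge in step 4.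

Step 4
Reactants: 6 2-(benzyloxy)-4-[2-(2,3-dimethoxyphenyl)ethenyl]-1-methoxybenzene
Product: 7 5-[2-(2,3-dimethoxyphenyl)ethyl]-2-methoxyphenol
Conditions: H2 (1 atm), 10% Pd/C, EtOAc–EtOH, rt
Reagents that add atoms: none
Why: Catalytic hydrogenation saturates the stilbene and hydrogenolyses the benzyl ether in one operation, while the aryl methyl ethers and the arenes are inert under these conditions.

Step 5
Reactants: 7 5-[2-(2,3-dimethoxyphenyl)ethyl]-2-methoxyphenol; 8 4-fluorobenzaldehyde
Product: 9 4-{5-[2-(2,3-dimethoxyphenyl)ethyl]-2-methoxyphenoxy}benzaldehyde
Conditions: K2CO3, DMF, 140 °C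
Reagents that add atoms: none
Why: Nucleophilic aromatic substitution (addition–elimination); the para formyl group stabilizes the Meisenheimer intermediate and fluoride is the best leaving group for this mechanism, so the electron-rich phenoxide of 7 should displace it cleanly.

Step 6
Reactants: 9 4-{5-[2-(2,3-dimethoxyphenyl)ethyl]-2-methoxyphenoxy}benzaldehyde
Product: 10 4-[2-(2,3-dimethoxyphenyl)ethyl]-2-(4-ethenylphenoxy)-1-methoxybenzene
Conditions: Ph3PCH3Br, KOtBu, THF, 0 °C → rt
Reagents that add atoms: methyltriphenylphosphonium bromide, C[P+](c1ccccc1)(c1ccccc1)c1ccccc1.[Br-]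
Why: Wittig methylenation of an aromatic aldehyde with the non-stabilized ylide is fast and needs no stereocontrol.

Step 7
Reactants: 10 4-[2-(2,3-dimethoxyphenyl)ethyl]-2-(4-ethenylphenoxy)-1-methoxybenzene
Product: 12 2-(4-{5-[2-(2,3-dimethoxyphenyl)ethyl]-2-methoxyphenoxy}phenyl)ethan-1-ol, via B-alkyl-9-borabicyclononane 11 (not isolated)
Conditions: 9-BBN, THF, 0 °C → rt; then NaOH (aq), H2O2, 0 °C → rt
Reagents that add atoms: hydrogen peroxide, OO (the hydroxyl oxygen); 9-borabicyclo[3.3.1]nonane, B1C2CCCC1CCC2 (boron of intermediate 11 only)
Why: Hydroboration–oxidation; the bulky 9-BBN places boron on the terminal carbon of the styrene almost exclusively, and alkaline peroxide replaces boron by hydroxyl with the ethers untouched.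

Step 8
Reactants: 12 2-(4-{5-[2-(2,3-dimethoxyphenyl)ethyl]-2-methoxyphenoxy}phenyl)ethan-1-ol
Product: 13 2-[4-(2-bromoethyl)phenoxy]-4-[2-(2,3-dimethoxyphenyl)ethyl]-1-methoxybenzene
Conditions: CBr4, PPh3, CH2Cl2, 0 °C → rt
Reagents that add atoms: carbon tetrabromide, BrC(Br)(Br)Br
Why: Appel reaction; the alkoxyphosphonium ion of the primary alcohol is displaced by bromide under neutral conditions that do not affect the ethers or the electron-rich rings.

Step 9
Reactants: 13 2-[4-(2-bromoethyl)phenoxy]-4-[2-(2,3-dimethoxyphenyl)ethyl]-1-methoxybenzene; 14 3-ethoxycyclohex-2-en-1-one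
Product: 17 3-[2-(4-{5-[2-(2,3-dimethoxyphenyl)ethyl]-2-methoxyphenoxy}phenyl)ethyl]cyclohex-2-en-1-one, via alkylmagnesium bromide 15 (not isolated), via tertiary allylic alcohol 16 (not isolated)
Conditions: Mg turnings (I2 cat.), THF, 40 °C; then 14, THF, 0 °C → rt; then 1 M HCl (aq), rt
Reagents that add atoms: water, O (the carbonyl oxygen of 17); magnesium, [Mg] (metal of intermediate 15 only)
Why: Magnesium inserts into the primary C–Br bond of 13 to give 15, which adds to the carbonyl carbon of 14 and forms the bromomagnesium alkoxide of racemic 16. On acidification the tertiary allylic hydroxyl ionizes, assisted by the ethoxy oxygen, to an O-ethyl oxocarbenium ion; water adds at the ethoxy-bearing carbon and ethanol is lost, so the chain ends on the β-carbon of a new enone. The closest known reaction type is the Stork–Danheiser alkylative 1,3-carbonyl transposition of 3-alkoxyenones with organomagnesium reagents. No ring is closed, and the carbinol centre of 16 is destroyed in the hydrolysis, so 17 is achiral. The step needs 1,2-addition rather than conjugate addition; the ethoxy donor deactivates the β-carbon of the vinylogous ester, which secures this. It also needs addition to outrun deprotonation at the α′-CH2 of 14, which an unbranched primary alkyl Grignard reagent at 0 °C should manage. The position of the chain relative to the carbonyl is then fixed by the transposition itself, and the rest of 13 contains only aryl ethers that are inert to the reagent and to dilute acid.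

Step 10
Reactants: 17 3-[2-(4-{5-[2-(2,3-dimethoxyphenyl)ethyl]-2-methoxyphenoxy}phenyl)ethyl]cyclohex-2-en-1-one
Product: 19 3-[2-(4-{5-[2-(2,3-dimethoxyphenyl)ethyl]-2-methoxyphenoxy}phenyl)ethyl]phenol, via cross-conjugated cyclohexadienone 18 (not isolated)
Conditions: Pd(TFA)2 (5 mol %), 2-(dimethylamino)pyridine (10 mol %), TsOH (20 mol %), O2 (1 atm), DMSO, 80 °C
Reagents that add atoms: none
Why: Aerobic palladium-catalysed dehydrogenation of a cyclohexenone, established for 3-substituted cyclohexenones as a route to meta-substituted phenols; a divalent palladium enolate forms at the α′-carbon, β-hydride elimination gives dienone 18, which tautomerizes to the phenol, and O2 returns zerovalent palladium to the divalent state.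

Step 11
Reactants: 19 3-[2-(4-{5-[2-(2,3-dimethoxyphenyl)ethyl]-2-methoxyphenoxy}phenyl)ethyl]phenol
Product: 20 3-[2-(3-{4-[2-(3-hydroxyphenyl)ethyl]phenoxy}-4-hydroxyphenyl)ethyl]benzene-1,2-diol (the target)
Conditions: BBr3 (6 equiv), CH2Cl2, −78 °C → rt; then MeOH, H2O, 0 °C
Reagents that add atoms: none
Why: Lewis-acid cleavage of aryl methyl ethers; boron coordinates each methoxy oxygen and bromide attacks the methyl carbon, while the diaryl ether, which has no alkyl carbon to attack, is retained and the borate esters are hydrolysed on work-up.

## Compound list

1 | isovanillin (3-hydroxy-4-methoxybenzaldehyde) | COc1ccc(C=O)cc1O | starting material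
2 | 3-(benzyloxy)-4-methoxybenzaldehyde | COc1ccc(C=O)cc1OCc1ccccc1 | intermediate
3 | 2,3-dimethoxybenzyl alcohol | COc1cccc(CO)c1OC | starting material
4 | (2,3-dimethoxybenzyl)triphenylphosphonium bromide | COc1cccc(C[P+](c2ccccc2)(c2ccccc2)c2ccccc2)c1OC.[Br-] | intermediate
5 | (2,3-dimethoxybenzylidene)triphenylphosphorane | COc1cccc(C=P(c2ccccc2)(c2ccccc2)c2ccccc2)c1OC | intermediate (not isolated)
6 | 2-(benzyloxy)-4-[2-(2,3-dimethoxyphenyl)ethenyl]-1-methoxybenzene (E/Z mixture) | COc1ccc(C=Cc2cccc(OC)c2OC)cc1OCc1ccccc1 | intermediate
7 | 5-[2-(2,3-dimethoxyphenyl)ethyl]-2-methoxyphenol | COc1ccc(CCc2cccc(OC)c2OC)cc1O | intermediate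
8 | 4-fluorobenzaldehyde | O=Cc1ccc(F)cc1 | starting material
9 | 4-{5-[2-(2,3-dimethoxyphenyl)ethyl]-2-methoxyphenoxy}benzaldehyde | COc1ccc(CCc2cccc(OC)c2OC)cc1Oc1ccc(C=O)cc1 | intermediate
10 | 4-[2-(2,3-dimethoxyphenyl)ethyl]-2-(4-ethenylphenoxy)-1-methoxybenzene | COc1ccc(CCc2cccc(OC)c2OC)cc1Oc1ccc(C=C)cc1 | intermediate
11 | 9-[2-(4-{5-[2-(2,3-dimethoxyphenyl)ethyl]-2-methoxyphenoxy}phenyl)ethyl]-9-borabicyclo[3.3.1]nonane | COc1ccc(CCc2cccc(OC)c2OC)cc1Oc1ccc(CCB2C3CCCC2CCC3)cc1 | intermediate (not isolated)
12 | 2-(4-{5-[2-(2,3-dimethoxyphenyl)ethyl]-2-methoxyphenoxy}phenyl)ethan-1-ol | COc1ccc(CCc2cccc(OC)c2OC)cc1Oc1ccc(CCO)cc1 | intermediate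
13 | 2-[4-(2-bromoethyl)phenoxy]-4-[2-(2,3-dimethoxyphenyl)ethyl]-1-methoxybenzene | COc1ccc(CCc2cccc(OC)c2OC)cc1Oc1ccc(CCBr)cc1 | intermediate
14 | 3-ethoxycyclohex-2-en-1-one | CCOC1=CC(=O)CCC1 | starting material
15 | [2-(4-{5-[2-(2,3-dimethoxyphenyl)ethyl]-2-methoxyphenoxy}phenyl)ethyl]magnesium bromide | COc1ccc(CCc2cccc(OC)c2OC)cc1Oc1ccc(CC[Mg]Br)cc1 | intermediate (not isolated)
16 | 3-ethoxy-1-[2-(4-{5-[2-(2,3-dimethoxyphenyl)ethyl]-2-methoxyphenoxy}phenyl)ethyl]cyclohex-2-en-1-ol (racemic, formed as its bromomagnesium alkoxide) | CCOC1=CC(O)(CCc2ccc(Oc3cc(CCc4cccc(OC)c4OC)ccc3OC)cc2)CCC1 | intermediate (not isolated)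
17 | 3-[2-(4-{5-[2-(2,3-dimethoxyphenyl)ethyl]-2-methoxyphenoxy}phenyl)ethyl]cyclohex-2-en-1-one | O=C1C=C(CCc2ccc(Oc3cc(CCc4cccc(OC)c4OC)ccc3OC)cc2)CCC1 | intermediate
18 | 3-[2-(4-{5-[2-(2,3-dimethoxyphenyl)ethyl]-2-methoxyphenoxy}phenyl)ethyl]cyclohexa-2,5-dien-1-one | O=C1C=CCC(CCc2ccc(Oc3cc(CCc4cccc(OC)c4OC)ccc3OC)cc2)=C1 | intermediate (not isolated)
19 | 3-[2-(4-{5-[2-(2,3-dimethoxyphenyl)ethyl]-2-methoxyphenoxy}phenyl)ethyl]phenol | Oc1cccc(CCc2ccc(Oc3cc(CCc4cccc(OC)c4OC)ccc3OC)cc2)c1 | intermediate
20 | 3-[2-(3-{4-[2-(3-hydroxyphenyl)ethyl]phenoxy}-4-hydroxyphenyl)ethyl]benzene-1,2-diol | Oc1cccc(CCc2ccc(Oc3cc(CCc4cccc(O)c4O)ccc3O)cc2)c1 | target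

## Step count and least certain steps

Total step count: 11. Longest linear sequence: 10 steps (from 1 through steps 1 and 3 to 11; equally from 3 through steps 2 to 11).

**Step 9 (key step).** The likely failures are Wurtz-type homocoupling during magnesium insertion and proton transfer from the α′-CH2 of 14 to the Grignard reagent, which would return the reduced hydrocarbon and unchanged 14. Incomplete hydrolysis of the enol ether is a lesser concern. Within the step, transmetalation of 15 with anhydrous CeCl3 before addition should suppress enolization. The fallback changes the bond-forming event to a cross-coupling. Starting from styrene 10, borane 11 is generated as in step 7 and, instead of being oxidized, is coupled in the same flask with purchased 3-bromocyclohex-2-en-1-one F1 under PdCl2(dppf) catalysis (K3PO4, aqueous THF–DMF, 50 °C). This B-alkyl Suzuki–Miyaura coupling forms the same ring A carbon–CH2 bond and rejoins the route at enone 17, bypassing 12 and 13.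

**Step 10.** The catalyst may stall by aggregation of zerovalent palladium before conversion is complete. Competing palladation of the electron-rich rings C and D, or dehydrogenation of the benzylic bridges towards stilbenes, may also lower selectivity. The fallback starts from 17: kinetic deprotonation at the α′-carbon (LiN(iPr)2, THF, −78 °C) and trapping with PhSeCl should give the α′-selenide 6-(phenylselanyl)-3-(2-arylethyl)cyclohex-2-en-1-one F2. Oxidation (H2O2, pyridine, CH2Cl2, 0 °C → rt) triggers selenoxide syn-elimination to dienone 18, which tautomerizes and rejoins the route at phenol 19.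

**Step 5.** Slow substitution at 140 °C leaves the phenoxide of 7 open to air oxidation, and carbonate with traces of water can consume 8 by disproportionation. The fallback replaces substitution by oxidative copper coupling. Starting from phenol 7, Chan–Lam arylation with (4-ethenylphenyl)boronic acid F3 (Cu(OAc)2, pyridine, 4 Å molecular sieves, CH2Cl2, air, rt) forms the diaryl ether at room temperature and rejoins the route directly at styrene 10, omitting 9 and step 6.

**Step 11.** Cleavage may stop at partially methylated stages if boron chelates of the ring D catechol precipitate, and the freed catechol may oxidize in air during work-up. The fallback changes the mode of C–O cleavage from Lewis-acid activation to nucleophilic displacement at the methyl carbon. Starting from 19, NaSEt in DMF at 130 °C under argon, followed by acidification, should give 20 directly without new intermediates.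

## Further compounds

F1 | step 9 | 3-bromocyclohex-2-en-1-one (purchased coupling partner) | O=C1C=C(Br)CCC1
F2 | step 10 | 6-(phenylselanyl)-3-[2-(4-{5-[2-(2,3-dimethoxyphenyl)ethyl]-2-methoxyphenoxy}phenyl)ethyl]cyclohex-2-en-1-one (racemic) | O=C1C=C(CCc2ccc(Oc3cc(CCc4cccc(OC)c4OC)ccc3OC)cc2)CCC1[Se]c1ccccc1
F3 | step 5 | (4-ethenylphenyl)boronic acid (purchased coupling partner) | C=Cc1ccc(B(O)O)cc1
F0 | step 11 | none | none
A1 | alternative 1 | 2-{4-[2-(3-methoxyphenyl)ethyl]phenoxy}-4-[2-(2,3-dimethoxyphenyl)ethyl]cyclohex-2-en-1-one (racemic) | O=C1CCC(CCc2cccc(OC)c2OC)C=C1Oc1ccc(CCc2cccc(OC)c2)cc1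
A2 | alternative 1 | 4-(2,3-dimethoxyphenyl)butanal | COc1cccc(CCCC=O)c1OC
A3 | alternative 1 | 1-{4-[2-(3-methoxyphenyl)ethyl]phenoxy}but-3-en-2-one | C=CC(=O)COc1ccc(CCc2cccc(OC)c2)cc1
A4 | alternative 1 | pyrrolidine | C1CCNC1
A5 | alternative 2 | methyl 2-hydroxy-6-[2-(4-{5-[2-(2,3-dimethoxyphenyl)ethyl]-2-methoxyphenoxy}phenyl)ethyl]benzoate | COC(=O)c1c(O)cccc1CCc1ccc(Oc2cc(CCc3cccc(OC)c3OC)ccc2OC)cc1
A6 | alternative 2 | 1-methoxy-1,3-bis(trimethylsilyloxy)buta-1,3-diene | COC(O[Si](C)(C)C)=CC(=C)O[Si](C)(C)C
A7 | alternative 2 | 1,1-dimethoxy-5-(4-{5-[2-(2,3-dimethoxyphenyl)ethyl]-2-methoxyphenoxy}phenyl)pentan-3-one | COC(OC)CC(=O)CCc1ccc(Oc2cc(CCc3cccc(OC)c3OC)ccc2OC)cc1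
A8 | alternative 2 | titanium tetrachloride | Cl[Ti](Cl)(Cl)Cl
A9 | alternative 3 | methyl 4-{5-[(2,3-dimethoxyphenyl)acetyl]-2-methoxyphenoxy}benzoate | COC(=O)c1ccc(Oc2cc(C(=O)Cc3cccc(OC)c3OC)ccc2OC)cc1
A10 | alternative 3 | (2,3-dimethoxyphenyl)acetyl chloride | COc1cccc(CC(Cl)=O)c1OC
A11 | alternative 3 | methyl 4-(2-methoxyphenoxy)benzoate | COC(=O)c1ccc(Oc2ccccc2OC)cc1
A12 | alternative 3 | tin tetrachloride | Cl[Sn](Cl)(Cl)Cl
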